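**Retrosynthetic overview**
1. Last operation: methanolysis of a phenolic acetate; the vanillate ester itself is carried from the first fragment onwards.
2. Five-membered ring (closed second): C8a–C1 is formed by a reductive, dehydrative Nazarov-type 4π-electrocyclisation of a dienyl carbinol under a chiral acid, which sets C8a, the C3=C3a alkene and the isopropyl-bearing carbon together.
3. Seven-membered ring (closed first): a rhodium-catalysed (5+2) cycloaddition forms C8–C8a and C3a–C4 in one operation from a 1-substituted vinylcyclopropane and an internal alkyne.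
4. Enabling feature: the arc C8–C7=C6(CH2O)–C5–C4 of the seven-membered ring is the ring-opened form of a 1-(acyloxymethyl)-1-vinylcyclopropane, and the ring-fusion carbons C8a and C3a (one carrying CH3, the other carrying C1–C3) are the two carbons of an alkyne.
5. Fragments: ethyl 1-formylcyclopropane-1-carboxylate, 4-(acetyloxy)-3-methoxybenzoic acid, 4-methylpent-1-en-3-one and prop-1-yn-1-ylmagnesium bromide.

Key step: step 5

Remark: positions are numbered as in 1,2,4,5,8,8a-hexahydroazulene (C8a = quaternary stereocentre, R in the target; C3 = isopropyl-bearing carbon; C6 = carbon bearing CH2O); compounds 1, 4, 6 and 7 (0.5 M in THF) are taken to be catalogue chemicals.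

**Step 1**
Reactants: 1 ethyl 1-formylcyclopropane-1-carboxylate
Product: 2 ethyl 1-ethenylcyclopropane-1-carboxylate
Conditions: CH3PPh3Br, KOC(CH3)3, THF, 0 °C to rt
Reagents that add atoms: methyltriphenylphosphonium bromide, C[P+](c1ccccc1)(c1ccccc1)c1ccccc1.[Br-]
Why: Wittig methylenation of a non-enolisable aldehyde, which the non-stabilised ylide should attack far faster than the ester.

**Step 2**
Reactants: 2 ethyl 1-ethenylcyclopropane-1-carboxylate
Product: 3 (1-ethenylcyclopropyl)methanol
Conditions: LiAlH4, Et2O, 0 °C; then H2O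
Reagents that add atoms: none
Why: hydride reduction of the ester to the primary alcohol; the isolated vinyl group and the cyclopropane are inert to LiAlH4.

**Step 3**
Reactants: 3 (1-ethenylcyclopropyl)methanol; 4 4-(acetyloxy)-3-methoxybenzoic acid
Product: 5 (1-ethenylcyclopropyl)methyl 4-(acetyloxy)-3-methoxybenzoate
Conditions: N,N'-dicyclohexylcarbodiimide, 4-(dimethylamino)pyridine (cat.), CH2Cl2, 0 °C to rt
Reagents that add atoms: none
Why: Steglich esterification acylates at oxygen, so the cyclopropylcarbinyl C–O bond is never broken and ring opening cannot occur; the phenol is masked as its acetate to prevent self-acylation.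

**Step 4**
Reactants: 6 4-methylpent-1-en-3-one; 7 prop-1-yn-1-ylmagnesium bromide
Product: 8 3-(propan-2-yl)hex-1-en-4-yn-3-ol (racemic)
Conditions: THF, −78 °C to 0 °C; then aq NH4Cl
Reagents that add atoms: none
Why: Grignard addition of an alkynyl reagent to an enone should go 1,2 and give the tertiary alcohol; its stereocentre is left racemic because it is erased in step 6.

**Step 5**
Reactants: 5 (1-ethenylcyclopropyl)methyl 4-(acetyloxy)-3-methoxybenzoate; 8 3-(propan-2-yl)hex-1-en-4-yn-3-ol
Product: 9 [5-(3-hydroxy-4-methylpent-1-en-3-yl)-4-methylcyclohepta-1,4-dien-1-yl]methyl 4-(acetyloxy)-3-methoxybenzoate (racemic at the carbinol carbon)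
Conditions: [Rh(CO)2Cl]2 (5 mol %), ClCH2CH2Cl, 80 °C
Reagents that add atoms: none
Why: Monovalent rhodium coordinates the vinylcyclopropane 5 and inserts into a cyclopropane C–C bond to give a trivalent-rhodium σ-alkyl/π-allyl metallacycle; the alkyne of 8 then inserts at the allyl terminus (bond from the former vinyl CH2 to the methyl-bearing alkyne carbon), and C(sp2)–C(sp3) reductive elimination joins the carbinol-bearing alkyne carbon to the former cyclopropane CH2. The closest known reaction type is the intermolecular rhodium-catalysed (5+2) cycloaddition of 1-substituted vinylcyclopropanes with alkynes, which is also the first stage of known (5+2)/Nazarov sequences to bicyclo[5.3.0]decanes. The seven-membered ring closes by reductive elimination from an eight-membered rhodacycle, that is, as a formal (5+2) cycloaddition in which both new bonds go to the two alkyne carbons. No new stereocentre is created; the carbinol centre of 8 is carried as the racemate and is destroyed in step 6. The step needs regioselectivity (methyl-bearing carbon to the vinyl-derived CH2) and chemoselectivity (alkyne, not the vinyl group of 8): the fully substituted carbinol group is far larger than methyl and should take the position remote from the first-formed C–C bond, alkynes insert much faster than alkenes, and the 1-substituent of 5 holds the vinyl group in the s-cis arrangement needed for ring cleavage.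

**Step 6**
Reactants: 9 [5-(3-hydroxy-4-methylpent-1-en-3-yl)-4-methylcyclohepta-1,4-dien-1-yl]methyl 4-(acetyloxy)-3-methoxybenzoate
Product: 12 [(8aR)-8a-methyl-3-(propan-2-yl)-1,2,4,5,8,8a-hexahydroazulen-6-yl]methyl 4-(acetyloxy)-3-methoxybenzoate, via pentadienyl cation 10 (not isolated), via bicyclic allyl cation 11 (not isolated)
Conditions: one enantiomer of 3,3'-bis(2,4,6-triisopropylphenyl)-1,1'-binaphthyl-2,2'-diyl N-(trifluoromethylsulfonyl)phosphoramide (10 mol %), Et3SiH (3 equiv), toluene, −40 °C
Reagents that add atoms: none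
Why: Proposed new method: the chiral acid should ionise the tertiary bis-allylic alcohol to pentadienyl cation 10, held as a contact ion pair; conrotatory 4π-electrocyclisation then forms C8a–C1, with the sense of rotation (and so the R configuration at C8a) set by the chiral counter-anion, the catalyst antipode being chosen by experiment. Et3SiH should deliver hydride to the unhindered CH terminus of allyl cation 11 so that the tetrasubstituted C3=C3a alkene remains. The closest known reaction types are the acid-mediated cyclisation of dienyl carbinols to cyclopentadienes (the route to pentamethylcyclopentadiene), the chiral N-triflylphosphoramide-catalysed dehydrative Nazarov-type electrocyclisation of aryl vinyl carbinols, the silane-interrupted Nazarov reaction and ionic hydrogenation.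

**Step 7**
Reactants: 12 [(8aR)-8a-methyl-3-(propan-2-yl)-1,2,4,5,8,8a-hexahydroazulen-6-yl]methyl 4-(acetyloxy)-3-methoxybenzoate
Product: 13 [(8aR)-8a-methyl-3-(propan-2-yl)-1,2,4,5,8,8a-hexahydroazulen-6-yl]methyl 4-hydroxy-3-methoxybenzoate (CNP0327126.2)
Conditions: K2CO3 (0.2 equiv), CH3OH, 0 °C
Reagents that add atoms: none
Why: transesterification of an aryl acetate is much faster than that of an alkyl benzoate, and the phenoxide formed further deactivates the vanillate carbonyl, so only the acetate should be removed; the stereocentre is not touched.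

**Compound list**
1 | ethyl 1-formylcyclopropane-1-carboxylate | CCOC(=O)C1(C=O)CC1 | starting material
2 | ethyl 1-ethenylcyclopropane-1-carboxylate | CCOC(=O)C1(C=C)CC1 | intermediate
3 | (1-ethenylcyclopropyl)methanol | OCC1(C=C)CC1 | intermediate
4 | 4-(acetyloxy)-3-methoxybenzoic acid | CC(=O)Oc1ccc(cc1OC)C(=O)O | starting material
5 | (1-ethenylcyclopropyl)methyl 4-(acetyloxy)-3-methoxybenzoate | CC(=O)Oc1ccc(cc1OC)C(=O)OCC1(C=C)CC1 | intermediate
6 | 4-methylpent-1-en-3-one | C=CC(=O)C(C)C | starting material
7 | prop-1-yn-1-ylmagnesium bromide | CC#C[Mg]Br | starting material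
8 | 3-(propan-2-yl)hex-1-en-4-yn-3-ol (racemic) | C=CC(O)(C(C)C)C#CC | intermediate
9 | [5-(3-hydroxy-4-methylpent-1-en-3-yl)-4-methylcyclohepta-1,4-dien-1-yl]methyl 4-(acetyloxy)-3-methoxybenzoate (racemic at the carbinol carbon) | CC(=O)Oc1ccc(cc1OC)C(=O)OCC1=CCC(C)=C(CC1)C(O)(C(C)C)C=C | intermediate
10 | pentadienyl cation formed by ionisation of 9 (one resonance form; counter-ion is the chiral phosphoramide anion) | CC(=O)Oc1ccc(cc1OC)C(=O)OCC1=CCC(C)=C(CC1)[C+](C(C)C)C=C | intermediate
11 | (8aR)-bicyclic allyl cation formed by electrocyclisation of 10 (one resonance form) | CC(=O)Oc1ccc(cc1OC)C(=O)OCC1=CC[C@@]2(C)CC=C(C(C)C)[C+]2CC1 | intermediate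
12 | [(8aR)-8a-methyl-3-(propan-2-yl)-1,2,4,5,8,8a-hexahydroazulen-6-yl]methyl 4-(acetyloxy)-3-methoxybenzoate | CC(=O)Oc1ccc(cc1OC)C(=O)OCC1=CC[C@@]2(C)CCC(C(C)C)=C2CC1 | intermediate
13 | [(8aR)-8a-methyl-3-(propan-2-yl)-1,2,4,5,8,8a-hexahydroazulen-6-yl]methyl 4-hydroxy-3-methoxybenzoate | COc1cc(C(=O)OCC2=CC[C@@]3(C)CCC(C(C)C)=C3CC2)ccc1O | target

**Step count**
Total steps: 7. Longest linear sequence: 6 steps (steps 1, 2, 3, 5, 6, 7); step 4 is the side branch.

**Steps most likely to fail**

1. Step 6 (proposed new method). What may go wrong: weak transfer of chirality from the counter-anion to the conrotatory ring closure, hydride capture of the open pentadienyl cation before it cyclises, or ionic hydrogenation of the C6=C7 or C3=C3a alkene. The fallback uses known chemistry, sets out from 9 and comes back at 12. Compound 9 is cyclised with 4-toluenesulfonic acid (cat.) in benzene at rt, the classical dehydrative electrocyclisation of dienyl carbinols, to the racemic cyclopentadiene [8a-methyl-3-(propan-2-yl)-4,5,8,8a-tetrahydroazulen-6-yl]methyl 4-(acetyloxy)-3-methoxybenzoate F1. Ionic hydrogenation of the diene (CF3CO2H, Et3SiH, CH2Cl2, −20 °C; proton to C1, hydride to C2) should give racemic [8a-methyl-3-(propan-2-yl)-1,2,4,5,8,8a-hexahydroazulen-6-yl]methyl 4-(acetyloxy)-3-methoxybenzoate F2. Preparative chromatography of F2 on a chiral stationary phase then delivers the (8aR) enantiomer, which is 12.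

2. Step 5. What may go wrong: slow insertion of the hindered, unactivated internal alkyne, insertion with the opposite orientation (regioisomeric cycloheptadiene), or loss of the tertiary hydroxyl at the metal. The fallback moves the cycloaddition to an electron-poor, slimmer alkyne and builds the carbinol afterwards; it sets out from 3 and 7 and comes back at 9.
   - Compound 3 is silylated (tert-butyldimethylsilyl chloride, imidazole) to tert-butyl[(1-ethenylcyclopropyl)methoxy]dimethylsilane F3.
   - Compound 7 is acylated with N-methoxy-N,2-dimethylpropanamide to 2-methylhex-4-yn-3-one F4.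
   - [Rh(CO)2Cl]2-catalysed (5+2) cycloaddition of F3 and F4 should give 1-[5-({[tert-butyl(dimethyl)silyl]oxy}methyl)-2-methylcyclohepta-1,4-dien-1-yl]-2-methylpropan-1-one F5.
   - Vinylmagnesium bromide with CeCl3 (THF, −78 °C) should add 1,2 to give 3-[5-({[tert-butyl(dimethyl)silyl]oxy}methyl)-2-methylcyclohepta-1,4-dien-1-yl]-4-methylpent-1-en-3-ol F6.
   - (n-C4H9)4NF removes the silyl group to give 3-[5-(hydroxymethyl)-2-methylcyclohepta-1,4-dien-1-yl]-4-methylpent-1-en-3-ol F7.
   - The primary allylic hydroxyl of F7 is esterified selectively with 4 (N,N'-dicyclohexylcarbodiimide, 4-(dimethylamino)pyridine) to give 9.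

3. Step 4. What may go wrong: conjugate addition to, and anionic polymerisation of, the vinyl ketone in competition with 1,2-addition. The fallback masks the enone double bond during the Grignard step; it sets out from 6 and 7 and comes back at 8. Conjugate addition of benzenethiol to 6 (triethylamine cat.) gives 4-methyl-1-(phenylsulfanyl)pentan-3-one F8. Compound 7 adds to this saturated ketone to give 1-(phenylsulfanyl)-3-(propan-2-yl)hex-4-yn-3-ol F9. Oxidation with NaIO4 gives 1-(benzenesulfinyl)-3-(propan-2-yl)hex-4-yn-3-ol F10, and thermal syn-elimination of the sulfoxide (toluene, 110 °C) should unveil the vinyl group of 8.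

**Further compounds**
F1 | step 6 | [8a-methyl-3-(propan-2-yl)-4,5,8,8a-tetrahydroazulen-6-yl]methyl 4-(acetyloxy)-3-methoxybenzoate (racemic) | CC(=O)Oc1ccc(cc1OC)C(=O)OCC1=CCC2(C)C=CC(C(C)C)=C2CC1
F2 | step 6 | [8a-methyl-3-(propan-2-yl)-1,2,4,5,8,8a-hexahydroazulen-6-yl]methyl 4-(acetyloxy)-3-methoxybenzoate (racemic) | CC(=O)Oc1ccc(cc1OC)C(=O)OCC1=CCC2(C)CCC(C(C)C)=C2CC1
F3 | step 5 | tert-butyl[(1-ethenylcyclopropyl)methoxy]dimethylsilane | CC(C)(C)[Si](C)(C)OCC1(C=C)CC1
F4 | step 5 | 2-methylhex-4-yn-3-one | CC#CC(=O)C(C)C
F5 | step 5 | 1-[5-({[tert-butyl(dimethyl)silyl]oxy}methyl)-2-methylcyclohepta-1,4-dien-1-yl]-2-methylpropan-1-one | CC(C)C(=O)C1=C(C)CC=C(CO[Si](C)(C)C(C)(C)C)CC1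
F6 | step 5 | 3-[5-({[tert-butyl(dimethyl)silyl]oxy}methyl)-2-methylcyclohepta-1,4-dien-1-yl]-4-methylpent-1-en-3-ol (racemic) | C=CC(O)(C(C)C)C1=C(C)CC=C(CO[Si](C)(C)C(C)(C)C)CC1
F7 | step 5 | 3-[5-(hydroxymethyl)-2-methylcyclohepta-1,4-dien-1-yl]-4-methylpent-1-en-3-ol (racemic) | C=CC(O)(C(C)C)C1=C(C)CC=C(CO)CC1
F8 | step 4 | 4-methyl-1-(phenylsulfanyl)pentan-3-one | CC(C)C(=O)CCSc1ccccc1
F9 | step 4 | 1-(phenylsulfanyl)-3-(propan-2-yl)hex-4-yn-3-ol (racemic) | CC#CC(O)(CCSc1ccccc1)C(C)C
F10 | step 4 | 1-(benzenesulfinyl)-3-(propan-2-yl)hex-4-yn-3-ol | CC#CC(O)(CCS(=O)c1ccccc1)C(C)C
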